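The chain is cut at the C10–C11 single bond, beside the C19-methyl-bearing C9=C10 alkene. A C13 triol fragment ending in a terminal enyne (C7=C8–C9≡C10H, C19 still absent) is methylaluminated under zirconocene catalysis, and the (E)-alkenylalane is coupled in the same flask, through zinc and palladium, with a C26 hexaenyl iodide that carries the dihydrofuran ring (O–C5′…C8′). One operation adds C19, sets the 9E geometry and forms C10–C11. The dihydrofuran comes from gold-catalysed cyclisation of an α-allenol (axis-to-centre transfer to C8′), the trans-5,6-diol from anti opening of a syn-oxirane.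

Key step: step 21

Remark: carotenoid numbering is used in the explanations (ring C1–C6, chain C7–C15, primed locants for the dihydrofuran half); compounds 1, 10, 17 and 21 are taken as commercial, and all polyene steps are assumed to run under argon with exclusion of light.

Step 1
Reactants: 1 (4R,6R)-4-hydroxy-2,2,6-trimethylcyclohexan-1-one
Product: 2 (4R,6R)-4-(tert-butyldimethylsilyloxy)-2,2,6-trimethylcyclohexan-1-one
Conditions: TBSCl, imidazole, DMF, rt
Reagents that add atoms: tert-butyldimethylsilyl chloride, CC(C)(C)[Si](C)(C)Cl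
Why: Silyl ether formation masks the C3 hydroxyl for the enolate chemistry and does not touch the C3 stereocentre.

Step 2
Reactants: 2 (4R,6R)-4-(tert-butyldimethylsilyloxy)-2,2,6-trimethylcyclohexan-1-one
Product: 4 (4R)-4-(tert-butyldimethylsilyloxy)-2,6,6-trimethylcyclohex-1-en-1-yl trifluoromethanesulfonate, via lithium enolate 3 (not isolated)
Conditions: LiN(i-Pr)2, THF, −78 °C; then PhNTf2, −78 °C to rt
Reagents that add atoms: N-phenylbis(trifluoromethanesulfonimide), O=S(=O)(N(c1ccccc1)S(=O)(=O)C(F)(F)F)C(F)(F)F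
Why: Only the C5 methine can be deprotonated (C1 is quaternary), so O-triflation of the single enolate (enol triflate formation) should give the tetrasubstituted C5=C6 vinyl triflate.

Step 3
Reactants: 4 (4R)-4-(tert-butyldimethylsilyloxy)-2,6,6-trimethylcyclohex-1-en-1-yl trifluoromethanesulfonate
Product: 5 methyl (4R)-4-(tert-butyldimethylsilyloxy)-2,6,6-trimethylcyclohex-1-ene-1-carboxylate
Conditions: Pd(OAc)2 (5 mol %), PPh3, CO (1 atm), MeOH, Et3N, DMF, 60 °C
Reagents that add atoms: carbon monoxide, [C-]#[O+]; methanol, CO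
Why: Palladium-catalysed alkoxycarbonylation (oxidative addition of zerovalent palladium into the vinyl triflate, CO insertion, methanolysis) installs C7 on C6.

Step 4
Reactants: 5 methyl (4R)-4-(tert-butyldimethylsilyloxy)-2,6,6-trimethylcyclohex-1-ene-1-carboxylate
Product: 6 [(4R)-4-(tert-butyldimethylsilyloxy)-2,6,6-trimethylcyclohex-1-en-1-yl]methanol
Conditions: i-Bu2AlH, CH2Cl2, −78 to 0 °C
Reagents that add atoms: none
Why: Hydride reduction of the conjugated ester gives the allylic alcohol that the asymmetric epoxidation needs.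

Step 5
Reactants: 6 [(4R)-4-(tert-butyldimethylsilyloxy)-2,6,6-trimethylcyclohex-1-en-1-yl]methanol
Product: 7 [(1R,4S,6R)-4-(tert-butyldimethylsilyloxy)-2,2,6-trimethyl-7-oxabicyclo[4.1.0]heptan-1-yl]methanol
Conditions: Ti(OiPr)4, D-(−)-diethyl tartrate, t-BuOOH, 4 Å molecular sieves, CH2Cl2, −20 °C
Reagents that add atoms: tert-butyl hydroperoxide, CC(C)(C)OO
Why: Sharpless asymmetric epoxidation; the titanium D-tartrate complex should deliver oxygen to the C5=C6 face opposite the C3 silyloxy group (reagent control), setting C5 (R, oxygen trans to C3–O) and C6.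

Step 6
Reactants: 7 [(1R,4S,6R)-4-(tert-butyldimethylsilyloxy)-2,2,6-trimethyl-7-oxabicyclo[4.1.0]heptan-1-yl]methanol
Product: 8 (1S,4S,6R)-4-(tert-butyldimethylsilyloxy)-2,2,6-trimethyl-7-oxabicyclo[4.1.0]heptane-1-carbaldehyde
Conditions: Dess–Martin periodinane, pyridine, CH2Cl2, 0 °C to rt
Reagents that add atoms: none
Why: Dess–Martin oxidation of the primary alcohol under buffered conditions spares the oxirane; the aldehyde has no α-hydrogen, so nothing can epimerise.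

Step 7
Reactants: 8 (1S,4S,6R)-4-(tert-butyldimethylsilyloxy)-2,2,6-trimethyl-7-oxabicyclo[4.1.0]heptane-1-carbaldehyde
Product: 9 (1R,4S,6R)-4-(tert-butyldimethylsilyloxy)-1-ethynyl-2,2,6-trimethyl-7-oxabicyclo[4.1.0]heptane
Conditions: dimethyl (1-diazo-2-oxopropyl)phosphonate, K2CO3, MeOH, 0 °C to rt
Reagents that add atoms: dimethyl (1-diazo-2-oxopropyl)phosphonate, CC(=O)C(=[N+]=[N-])P(=O)(OC)OC
Why: Ohira–Bestmann (Seyferth–Gilbert) homologation converts the non-enolisable aldehyde into the terminal alkyne C7≡C8 under mild base.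

Step 8
Reactants: 10 ethyl 3-oxobutanoate
Product: 11 ethyl (2E)-3-(trifluoromethylsulfonyloxy)but-2-enoate
Conditions: Tf2O, aq. Me4NOH, hexane, 5 °C
Reagents that add atoms: trifluoromethanesulfonic anhydride, O=S(=O)(OS(=O)(=O)C(F)(F)F)C(F)(F)F
Why: O-triflation of the non-chelated tetramethylammonium enolate (enol triflate formation) should give the E isomer, with the triflate trans to the ester.

Step 9
Reactants: 9 (1R,4S,6R)-4-(tert-butyldimethylsilyloxy)-1-ethynyl-2,2,6-trimethyl-7-oxabicyclo[4.1.0]heptane; 11 ethyl (2E)-3-(trifluoromethylsulfonyloxy)but-2-enoate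
Product: 12 ethyl (2E)-5-[(1R,4S,6R)-4-(tert-butyldimethylsilyloxy)-2,2,6-trimethyl-7-oxabicyclo[4.1.0]heptan-1-yl]-3-methylpent-2-en-4-ynoate
Conditions: Pd(PPh3)4 (5 mol %), CuI (10 mol %), i-Pr2NH, THF, rt
Reagents that add atoms: none
Why: Sonogashira coupling of the terminal alkyne with the activated vinyl triflate forms C8–C9 with retention, giving the 9E enynoate.

Step 10
Reactants: 12 ethyl (2E)-5-[(1R,4S,6R)-4-(tert-butyldimethylsilyloxy)-2,2,6-trimethyl-7-oxabicyclo[4.1.0]heptan-1-yl]-3-methylpent-2-en-4-ynoate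
Product: 13 (2E)-5-[(2R,4S)-4-(tert-butyldimethylsilyloxy)-2-hydroxy-2,6,6-trimethylcyclohexylidene]-3-methylpenta-2,4-dien-1-ol with the (R) allene axis
Conditions: i-Bu2AlH (5 equiv), CH2Cl2, 0 °C; aqueous work-up
Reagents that add atoms: none
Why: Ester reduction is followed by SN2′ hydride opening of the alkynyl oxirane by aluminium bound to the oxirane oxygen, a reduction type known to turn the (5R,6R)-oxirane into the (6R)-allene while C5–O is retained.

Step 11
Reactants: 13 (2E)-5-[(2R,4S)-4-(tert-butyldimethylsilyloxy)-2-hydroxy-2,6,6-trimethylcyclohexylidene]-3-methylpenta-2,4-dien-1-ol with the (R) allene axis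
Product: 14 (2E)-3-[(2S,6S,7aR)-6-(tert-butyldimethylsilyloxy)-4,4,7a-trimethyl-2,4,5,6,7,7a-hexahydro-1-benzofuran-2-yl]but-2-en-1-ol
Conditions: AuCl3 (5 mol %), THF, 0 °C to rt, dark
Reagents that add atoms: none
Why: Gold-catalysed 5-endo cycloisomerisation of the α-hydroxyallene: the C5 oxygen attacks C8 anti to gold on the C7=C8 bond and protodeauration follows, so the axis is transferred to the centre and the (5R,6R)-allenol should give C8 as S (C9 cis to the C5 methyl).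

Step 12
Reactants: 14 (2E)-3-[(2S,6S,7aR)-6-(tert-butyldimethylsilyloxy)-4,4,7a-trimethyl-2,4,5,6,7,7a-hexahydro-1-benzofuran-2-yl]but-2-en-1-ol
Product: 16 {(2E)-3-[(2S,6S,7aR)-6-(tert-butyldimethylsilyloxy)-4,4,7a-trimethyl-2,4,5,6,7,7a-hexahydro-1-benzofuran-2-yl]but-2-en-1-yl}triphenylphosphonium bromide, via allylic bromide 15 (not isolated)
Conditions: PPh3 (2.5 equiv), CBr4 (1.2 equiv), CH2Cl2, 0 °C to rt
Reagents that add atoms: triphenylphosphine, c1ccc(cc1)P(c1ccccc1)c1ccccc1; carbon tetrabromide, BrC(Br)(Br)Br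
Why: Appel bromination of the primary allylic alcohol and quaternisation of the bromide by the excess phosphine give the Wittig salt without acid, which the allylic C8 ether would not tolerate.

Step 13
Reactants: 16 {(2E)-3-[(2S,6S,7aR)-6-(tert-butyldimethylsilyloxy)-4,4,7a-trimethyl-2,4,5,6,7,7a-hexahydro-1-benzofuran-2-yl]but-2-en-1-yl}triphenylphosphonium bromide; 17 (2E,4E,6E)-2,7-dimethylocta-2,4,6-trienedial
Product: 19 (2E,4E,6E,8E,10E)-11-[(2S,6S,7aR)-6-(tert-butyldimethylsilyloxy)-4,4,7a-trimethyl-2,4,5,6,7,7a-hexahydro-1-benzofuran-2-yl]-2,7-dimethyldodeca-2,4,6,8,10-pentaenal, via phosphorus ylide 18 (not isolated)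
Conditions: 17 (3 equiv), NaOMe, MeOH/CH2Cl2, 0 °C to rt; then heptane, 60 °C
Reagents that add atoms: none
Why: Wittig olefination of one formyl group of the excess dialdehyde forms C11′=C12′, and the sterically hindered Z isomer at this bond should equilibrate to E on gentle heating.

Step 14
Reactants: 19 (2E,4E,6E,8E,10E)-11-[(2S,6S,7aR)-6-(tert-butyldimethylsilyloxy)-4,4,7a-trimethyl-2,4,5,6,7,7a-hexahydro-1-benzofuran-2-yl]-2,7-dimethyldodeca-2,4,6,8,10-pentaenal
Product: 20 (2S,6S,7aR)-6-(tert-butyldimethylsilyloxy)-2-[(2E,4E,6E,8E,10E,12E)-13-iodo-6,11-dimethyltrideca-2,4,6,8,10,12-hexaen-2-yl]-4,4,7a-trimethyl-2,4,5,6,7,7a-hexahydro-1-benzofuran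
Conditions: CrCl2 (6 equiv), CHI3 (2 equiv), THF, 0 °C, dark
Reagents that add atoms: iodoform, IC(I)I
Why: Takai iodo-olefination adds C11 as an (E)-vinyl iodide through anti elimination from the gem-dichromium adduct.

Step 15
Reactants: 4 (4R)-4-(tert-butyldimethylsilyloxy)-2,6,6-trimethylcyclohex-1-en-1-yl trifluoromethanesulfonate; 21 1,4-bis(trimethylsilyl)buta-1,3-diyne
Product: 24 tert-butyldimethyl({(1R)-3,5,5-trimethyl-4-[4-(trimethylsilyl)buta-1,3-diyn-1-yl]cyclohex-3-en-1-yl}oxy)silane, via lithium acetylide 22 (not isolated), via alkynylzinc chloride 23 (not isolated)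
Conditions: 21, MeLi·LiBr, THF, rt; ZnCl2, 0 °C; then 4, Pd(PPh3)4 (5 mol %), THF, 50 °C
Reagents that add atoms: none
Why: Mono-desilylation of the diyne by methyllithium, transmetalation to zinc and Negishi alkynylation of the vinyl triflate attach C7–C10 as a diyne to C6.

Step 16
Reactants: 24 tert-butyldimethyl({(1R)-3,5,5-trimethyl-4-[4-(trimethylsilyl)buta-1,3-diyn-1-yl]cyclohex-3-en-1-yl}oxy)silane
Product: 25 (1R)-4-(buta-1,3-diyn-1-yl)-3,5,5-trimethylcyclohex-3-en-1-ol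
Conditions: n-Bu4NF, THF, 0 °C to rt; used directly in solution
Reagents that add atoms: none
Why: Fluoride-mediated desilylation removes both the O-silyl and the C-silyl group and frees the C3 hydroxyl that directs the next step.

Step 17
Reactants: 25 (1R)-4-(buta-1,3-diyn-1-yl)-3,5,5-trimethylcyclohex-3-en-1-ol
Product: 26 (1S,4S,6S)-1-(buta-1,3-diyn-1-yl)-2,2,6-trimethyl-7-oxabicyclo[4.1.0]heptan-4-ol
Conditions: VO(acac)2 (5 mol %), t-BuOOH, toluene, rt
Reagents that add atoms: tert-butyl hydroperoxide, CC(C)(C)OO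
Why: Vanadium-catalysed hydroxyl-directed epoxidation: the vanadate ester of the homoallylic C3 hydroxyl should deliver oxygen to the C5=C6 face cis to that hydroxyl, giving the syn-oxirane.

Step 18
Reactants: 26 (1S,4S,6S)-1-(buta-1,3-diyn-1-yl)-2,2,6-trimethyl-7-oxabicyclo[4.1.0]heptan-4-ol
Product: 27 (1S,2R,4S)-1-(buta-1,3-diyn-1-yl)-2,6,6-trimethylcyclohexane-1,2,4-triol
Conditions: HClO4 (cat.), THF/H2O, 0 °C
Reagents that add atoms: water, O
Why: Acid-catalysed trans-diaxial oxirane hydrolysis: water should attack the tertiary C5 (C6 is deactivated by the electron-withdrawing diynyl group) from the face opposite the oxirane oxygen, inverting C5 to R (hydroxyl trans to the C3 and C6 hydroxyls) while C6 keeps its C–O bond.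

Step 19
Reactants: 27 (1S,2R,4S)-1-(buta-1,3-diyn-1-yl)-2,6,6-trimethylcyclohexane-1,2,4-triol
Product: 28 (1R,2R,4S)-1-[(1E)-but-1-en-3-yn-1-yl]-2,6,6-trimethylcyclohexane-1,2,4-triol
Conditions: LiAlH4, THF, 0 °C to rt; aqueous work-up
Reagents that add atoms: none
Why: Alkoxide-directed trans-hydroalumination of the propargylic C7≡C8 bond (propargylic alcohol to (E)-allylic alcohol reduction) sets the 7E alkene, while the terminal alkyne is protected as its acetylide.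

Step 20
Reactants: 28 (1R,2R,4S)-1-[(1E)-but-1-en-3-yn-1-yl]-2,6,6-trimethylcyclohexane-1,2,4-triol
Product: 29 (1R,2R,4S)-1-[(1E)-but-1-en-3-yn-1-yl]-2,6,6-trimethyl-1,2,4-tris(trimethylsilyloxy)cyclohexane
Conditions: N-(trimethylsilyl)imidazole, CH2Cl2, 40 °C
Reagents that add atoms: N-(trimethylsilyl)imidazole, C[Si](C)(C)n1ccnc1
Why: Silyl ether formation with a neutral, strong silyl donor covers the secondary and both hindered tertiary hydroxyls, so no protic site meets the organoaluminium reagent.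

Step 21
Reactants: 29 (1R,2R,4S)-1-[(1E)-but-1-en-3-yn-1-yl]-2,6,6-trimethyl-1,2,4-tris(trimethylsilyloxy)cyclohexane; 20 (2S,6S,7aR)-6-(tert-butyldimethylsilyloxy)-2-[(2E,4E,6E,8E,10E,12E)-13-iodo-6,11-dimethyltrideca-2,4,6,8,10,12-hexaen-2-yl]-4,4,7a-trimethyl-2,4,5,6,7,7a-hexahydro-1-benzofuran
Product: 31 3′-O-(tert-butyldimethylsilyl)-3,5,6-tris-O-(trimethylsilyl) ether of the target tetrol, via alkenylalane 30 (not isolated)
Conditions: AlMe3 (3 equiv), Cp2ZrCl2 (0.5 equiv), ClCH2CH2Cl, 0 °C to rt; evaporate; then 20, ZnCl2 (cocatalyst), Pd2(dba)3 (2.5 mol %), P(2-furyl)3 (10 mol %), THF/DMF, rt, dark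
Reagents that add atoms: trimethylaluminium, C[Al](C)C
Why: Methylzirconocene species formed from Cp2ZrCl2 and AlMe3 add methyl and aluminium syn across the terminal C9≡C10 bond of 29 (methyl to internal C9, aluminium to C10), and the alane 30 transmetalates through zinc to palladium, which has undergone oxidative addition into the C11–I bond of 20; reductive elimination then forms C10–C11 with retention at both alkenes. The closest known reaction type is the one-pot zirconium-catalysed carboalumination and palladium–zinc (Negishi) alkenyl–alkenyl coupling used to build isoprenoid polyenes from terminal enynes. No ring is closed and no stereocentre is formed; the new stereo-elements are the 9E geometry, fixed by the syn carbometalation, and the 11E geometry, carried over from the iodide. The step needs regioselective methyl delivery to C9, which the terminal alkyne conjugated to C7=C8 secures, and survival of the allylic C6 and C8′ ethers, for which all four hydroxyls are silylated, excess AlMe3 is stripped before 20 is added and the donor solvents temper the Lewis acids.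

Step 22
Reactants: 31 3′-O-(tert-butyldimethylsilyl)-3,5,6-tris-O-(trimethylsilyl) ether of the target tetrol
Product: 32 (3S,5R,6R,3′S,5′R,8′S)-5′,8′-epoxy-5,6,5′,8′-tetrahydro-β,β-carotene-3,5,6,3′-tetrol (CNP0210286.3)
Conditions: n-Bu4NF, THF, 0 °C to rt, dark
Reagents that add atoms: none
Why: Fluoride-mediated desilylation cleaves the four silyl ethers without acid, so the dihydrofuran, the tertiary allylic alcohol and the polyene should survive.

Compound list

1 | (4R,6R)-4-hydroxy-2,2,6-trimethylcyclohexan-1-one ((−)-actinol) | O=C1C(C)(C)C[C@H](O)C[C@H]1C | starting material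
2 | (4R,6R)-4-(tert-butyldimethylsilyloxy)-2,2,6-trimethylcyclohexan-1-one | O=C1C(C)(C)C[C@H](O[Si](C)(C)C(C)(C)C)C[C@H]1C | intermediate
3 | lithium (4R)-4-(tert-butyldimethylsilyloxy)-2,6,6-trimethylcyclohex-1-en-1-olate | CC1=C(O[Li])C(C)(C)C[C@H](O[Si](C)(C)C(C)(C)C)C1 | intermediate
4 | (4R)-4-(tert-butyldimethylsilyloxy)-2,6,6-trimethylcyclohex-1-en-1-yl trifluoromethanesulfonate | CC1=C(OS(=O)(=O)C(F)(F)F)C(C)(C)C[C@H](O[Si](C)(C)C(C)(C)C)C1 | intermediate
5 | methyl (4R)-4-(tert-butyldimethylsilyloxy)-2,6,6-trimethylcyclohex-1-ene-1-carboxylate | CC1=C(C(=O)OC)C(C)(C)C[C@H](O[Si](C)(C)C(C)(C)C)C1 | intermediate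
6 | [(4R)-4-(tert-butyldimethylsilyloxy)-2,6,6-trimethylcyclohex-1-en-1-yl]methanol | CC1=C(CO)C(C)(C)C[C@H](O[Si](C)(C)C(C)(C)C)C1 | intermediate
7 | [(1R,4S,6R)-4-(tert-butyldimethylsilyloxy)-2,2,6-trimethyl-7-oxabicyclo[4.1.0]heptan-1-yl]methanol (oxirane trans to the silyloxy group) | OC[C@]12C(C)(C)C[C@H](O[Si](C)(C)C(C)(C)C)C[C@@]1(C)O2 | intermediate
8 | (1S,4S,6R)-4-(tert-butyldimethylsilyloxy)-2,2,6-trimethyl-7-oxabicyclo[4.1.0]heptane-1-carbaldehyde | O=C[C@]12C(C)(C)C[C@H](O[Si](C)(C)C(C)(C)C)C[C@@]1(C)O2 | intermediate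
9 | (1R,4S,6R)-4-(tert-butyldimethylsilyloxy)-1-ethynyl-2,2,6-trimethyl-7-oxabicyclo[4.1.0]heptane | C#C[C@]12C(C)(C)C[C@H](O[Si](C)(C)C(C)(C)C)C[C@@]1(C)O2 | intermediate
10 | ethyl 3-oxobutanoate | CCOC(=O)CC(C)=O | starting material
11 | ethyl (2E)-3-(trifluoromethylsulfonyloxy)but-2-enoate | CCOC(=O)/C=C(\C)OS(=O)(=O)C(F)(F)F | intermediate
12 | ethyl (2E)-5-[(1R,4S,6R)-4-(tert-butyldimethylsilyloxy)-2,2,6-trimethyl-7-oxabicyclo[4.1.0]heptan-1-yl]-3-methylpent-2-en-4-ynoate | CCOC(=O)/C=C(\C)C#C[C@]12C(C)(C)C[C@H](O[Si](C)(C)C(C)(C)C)C[C@@]1(C)O2 | intermediate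
13 | (2E)-5-[(2R,4S)-4-(tert-butyldimethylsilyloxy)-2-hydroxy-2,6,6-trimethylcyclohexylidene]-3-methylpenta-2,4-dien-1-ol, (R) allene axis (carotenoid 3S,5R,6R) | CC1(C)C[C@H](O[Si](C)(C)C(C)(C)C)C[C@@](C)(O)C1=[C@]=C/C(C)=C/CO | intermediate
14 | (2E)-3-[(2S,6S,7aR)-6-(tert-butyldimethylsilyloxy)-4,4,7a-trimethyl-2,4,5,6,7,7a-hexahydro-1-benzofuran-2-yl]but-2-en-1-ol | OC/C=C(\C)[C@@H]1C=C2C(C)(C)C[C@H](O[Si](C)(C)C(C)(C)C)C[C@@]2(C)O1 | intermediate
15 | (2S,6S,7aR)-2-[(2E)-4-bromobut-2-en-2-yl]-6-(tert-butyldimethylsilyloxy)-4,4,7a-trimethyl-2,4,5,6,7,7a-hexahydro-1-benzofuran | BrC/C=C(\C)[C@@H]1C=C2C(C)(C)C[C@H](O[Si](C)(C)C(C)(C)C)C[C@@]2(C)O1 | intermediate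
16 | {(2E)-3-[(2S,6S,7aR)-6-(tert-butyldimethylsilyloxy)-4,4,7a-trimethyl-2,4,5,6,7,7a-hexahydro-1-benzofuran-2-yl]but-2-en-1-yl}triphenylphosphonium bromide | [Br-].c1ccccc1[P+](c1ccccc1)(c1ccccc1)C/C=C(\C)[C@@H]1C=C2C(C)(C)C[C@H](O[Si](C)(C)C(C)(C)C)C[C@@]2(C)O1 | intermediate
17 | (2E,4E,6E)-2,7-dimethylocta-2,4,6-trienedial | O=C/C(C)=C/C=C/C=C(\C)C=O | starting material
18 | {(2E)-3-[(2S,6S,7aR)-6-(tert-butyldimethylsilyloxy)-4,4,7a-trimethyl-2,4,5,6,7,7a-hexahydro-1-benzofuran-2-yl]but-2-en-1-ylidene}triphenylphosphorane | c1ccccc1P(c1ccccc1)(c1ccccc1)=C/C=C(\C)[C@@H]1C=C2C(C)(C)C[C@H](O[Si](C)(C)C(C)(C)C)C[C@@]2(C)O1 | intermediate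
19 | (2E,4E,6E,8E,10E)-11-[(2S,6S,7aR)-6-(tert-butyldimethylsilyloxy)-4,4,7a-trimethyl-2,4,5,6,7,7a-hexahydro-1-benzofuran-2-yl]-2,7-dimethyldodeca-2,4,6,8,10-pentaenal | O=C/C(C)=C/C=C/C=C(C)/C=C/C=C(\C)[C@@H]1C=C2C(C)(C)C[C@H](O[Si](C)(C)C(C)(C)C)C[C@@]2(C)O1 | intermediate
20 | (2S,6S,7aR)-6-(tert-butyldimethylsilyloxy)-2-[(2E,4E,6E,8E,10E,12E)-13-iodo-6,11-dimethyltrideca-2,4,6,8,10,12-hexaen-2-yl]-4,4,7a-trimethyl-2,4,5,6,7,7a-hexahydro-1-benzofuran | I/C=C/C(C)=C/C=C/C=C(C)/C=C/C=C(\C)[C@@H]1C=C2C(C)(C)C[C@H](O[Si](C)(C)C(C)(C)C)C[C@@]2(C)O1 | intermediate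
21 | 1,4-bis(trimethylsilyl)buta-1,3-diyne | C[Si](C)(C)C#CC#C[Si](C)(C)C | starting material
22 | [4-(trimethylsilyl)buta-1,3-diyn-1-yl]lithium | [Li]C#CC#C[Si](C)(C)C | intermediate
23 | chloro[4-(trimethylsilyl)buta-1,3-diyn-1-yl]zinc | Cl[Zn]C#CC#C[Si](C)(C)C | intermediate
24 | tert-butyldimethyl({(1R)-3,5,5-trimethyl-4-[4-(trimethylsilyl)buta-1,3-diyn-1-yl]cyclohex-3-en-1-yl}oxy)silane | CC1=C(C#CC#C[Si](C)(C)C)C(C)(C)C[C@H](O[Si](C)(C)C(C)(C)C)C1 | intermediate
25 | (1R)-4-(buta-1,3-diyn-1-yl)-3,5,5-trimethylcyclohex-3-en-1-ol | CC1=C(C#CC#C)C(C)(C)C[C@H](O)C1 | intermediate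
26 | (1S,4S,6S)-1-(buta-1,3-diyn-1-yl)-2,2,6-trimethyl-7-oxabicyclo[4.1.0]heptan-4-ol (oxirane cis to the hydroxyl) | C#CC#C[C@@]12C(C)(C)C[C@H](O)C[C@]1(C)O2 | intermediate
27 | (1S,2R,4S)-1-(buta-1,3-diyn-1-yl)-2,6,6-trimethylcyclohexane-1,2,4-triol | C#CC#C[C@@]1(O)C(C)(C)C[C@H](O)C[C@@]1(C)O | intermediate
28 | (1R,2R,4S)-1-[(1E)-but-1-en-3-yn-1-yl]-2,6,6-trimethylcyclohexane-1,2,4-triol | C#C/C=C/[C@@]1(O)C(C)(C)C[C@H](O)C[C@@]1(C)O | intermediate
29 | (1R,2R,4S)-1-[(1E)-but-1-en-3-yn-1-yl]-2,6,6-trimethyl-1,2,4-tris(trimethylsilyloxy)cyclohexane | C#C/C=C/[C@@]1(O[Si](C)(C)C)C(C)(C)C[C@H](O[Si](C)(C)C)C[C@@]1(C)O[Si](C)(C)C | intermediate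
30 | dimethyl{(1E,3E)-2-methyl-4-[(1R,2R,4S)-2,6,6-trimethyl-1,2,4-tris(trimethylsilyloxy)cyclohexyl]buta-1,3-dien-1-yl}aluminium | C[Al](C)/C=C(C)/C=C/[C@@]1(O[Si](C)(C)C)C(C)(C)C[C@H](O[Si](C)(C)C)C[C@@]1(C)O[Si](C)(C)C | intermediate
31 | 3′-O-(tert-butyldimethylsilyl)-3,5,6-tris-O-(trimethylsilyl) ether of (3S,5R,6R,3′S,5′R,8′S)-5′,8′-epoxy-5,6,5′,8′-tetrahydro-β,β-carotene-3,5,6,3′-tetrol | CC(/C=C/C=C(C)/C=C/[C@@]1(O[Si](C)(C)C)C(C)(C)C[C@H](O[Si](C)(C)C)C[C@@]1(C)O[Si](C)(C)C)=C\C=C\C=C(C)\C=C\C=C(/C)[C@@H]1C=C2C(C)(C)C[C@H](O[Si](C)(C)C(C)(C)C)C[C@@]2(C)O1 | intermediate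
32 | (3S,5R,6R,3′S,5′R,8′S)-5′,8′-epoxy-5,6,5′,8′-tetrahydro-β,β-carotene-3,5,6,3′-tetrol (CNP0210286.3) | CC(/C=C/C=C(C)/C=C/[C@@]1(O)C(C)(C)C[C@H](O)C[C@@]1(C)O)=C\C=C\C=C(C)\C=C\C=C(/C)[C@@H]1C=C2C(C)(C)C[C@H](O)C[C@@]2(C)O1 | target

Total step count: 22. Longest linear sequence: 15 steps (steps 1–7, 9–14, 21 and 22).

Steps most likely to fail

Step 21. The aluminium and zinc Lewis acids may ionise the allylic C8′–O bond of the dihydrofuran in 20 and scramble C8′, or transmetalation of the hindered alane may be too slow, so that the polyenyl iodide decomposes before it couples. The fallback replaces the one-pot alane coupling by a Stille coupling under neutral conditions. It sets out from 29 and 19 and comes back at 31. Compound 29 is methylaluminated as in step 21 and the alane 30 is cleaved with I2 (THF, −30 °C) to the dienyl iodide (1R,2R,4S)-1-[(1E,3E)-4-iodo-3-methylbuta-1,3-dien-1-yl]-2,6,6-trimethyl-1,2,4-tris(trimethylsilyloxy)cyclohexane F1. Aldehyde 19 is taken through a chromium-mediated stannyl-olefination (Bu3SnCHBr2, CrCl2, LiI, THF/DMF) to the hexaenylstannane tributyl[(1E,3E,5E,7E,9E,11E)-12-{(2S,6S,7aR)-6-(tert-butyldimethylsilyloxy)-4,4,7a-trimethyl-2,4,5,6,7,7a-hexahydro-1-benzofuran-2-yl}-3,8-dimethyltrideca-1,3,5,7,9,11-hexaen-1-yl]stannane F2. F1 and F2 are joined with Pd2(dba)3 and AsPh3 in N-methylpyrrolidone at rt to give 31.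

Step 18. Water may open the oxirane at the wrong carbon, or the C5 cation may escape by ring contraction (1,2-shift) or by elimination to an allylic alcohol. The fallback opens the trans-oxirane at the allylic C6 instead of the syn-oxirane at C5. It sets out from 8 and comes back at 28. Takai olefination of 8 (CHI3, CrCl2, THF) gives the epoxy vinyl iodide (1S,4S,6R)-4-(tert-butyldimethylsilyloxy)-1-[(E)-2-iodoethenyl]-2,2,6-trimethyl-7-oxabicyclo[4.1.0]heptane F3. Dilute HClO4 in THF/H2O should open F3 at the allylic C6 with inversion to the trans-diol (1R,2R,4S)-4-(tert-butyldimethylsilyloxy)-1-[(E)-2-iodoethenyl]-2,6,6-trimethylcyclohexane-1,2-diol F4; the C6 epimer, if formed, would have to be removed by chromatography. Sonogashira coupling of F4 with ethynyltrimethylsilane (Pd(PPh3)4, CuI, i-Pr2NH) gives the silylated enyne (1R,2R,4S)-4-(tert-butyldimethylsilyloxy)-2,6,6-trimethyl-1-[(1E)-4-(trimethylsilyl)but-1-en-3-yn-1-yl]cyclohexane-1,2-diol F5, and n-Bu4NF removes both silyl groups to give 28.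

Step 11. The gold Lewis acid may reopen the product at C8 and erode the axis-to-centre transfer, or the vinylallene may enter a competing gold-mediated carbocyclisation. The fallback uses the classical acid-induced rearrangement of a 5,6-oxirane to the 5,8-furanoid. It sets out from 8 and comes back at 14. Horner–Wadsworth–Emmons reaction of 8 with triethyl 3-methyl-4-phosphonocrotonate (NaH, THF) gives the epoxy dienoate ethyl (2E,4E)-5-[(1S,4S,6R)-4-(tert-butyldimethylsilyloxy)-2,2,6-trimethyl-7-oxabicyclo[4.1.0]heptan-1-yl]-3-methylpenta-2,4-dienoate F6. Reduction with i-Bu2AlH gives the epoxy dienol (2E,4E)-5-[(1S,4S,6R)-4-(tert-butyldimethylsilyloxy)-2,2,6-trimethyl-7-oxabicyclo[4.1.0]heptan-1-yl]-3-methylpenta-2,4-dien-1-ol F7. Brief treatment of F7 with pyridinium p-toluenesulfonate in CH2Cl2 should give 14 together with its C8 epimer (2E)-3-[(2R,6S,7aR)-6-(tert-butyldimethylsilyloxy)-4,4,7a-trimethyl-2,4,5,6,7,7a-hexahydro-1-benzofuran-2-yl]but-2-en-1-ol F8, from which 14 is separated by chromatography.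

Further compounds

F1 | step 21 | (1R,2R,4S)-1-[(1E,3E)-4-iodo-3-methylbuta-1,3-dien-1-yl]-2,6,6-trimethyl-1,2,4-tris(trimethylsilyloxy)cyclohexane | I/C=C(C)/C=C/[C@@]1(O[Si](C)(C)C)C(C)(C)C[C@H](O[Si](C)(C)C)C[C@@]1(C)O[Si](C)(C)C
F2 | step 21 | tributyl[(1E,3E,5E,7E,9E,11E)-12-{(2S,6S,7aR)-6-(tert-butyldimethylsilyloxy)-4,4,7a-trimethyl-2,4,5,6,7,7a-hexahydro-1-benzofuran-2-yl}-3,8-dimethyltrideca-1,3,5,7,9,11-hexaen-1-yl]stannane | CCCC[Sn](CCCC)(CCCC)/C=C/C(C)=C/C=C/C=C(C)/C=C/C=C(\C)[C@@H]1C=C2C(C)(C)C[C@H](O[Si](C)(C)C(C)(C)C)C[C@@]2(C)O1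
F3 | step 18 | (1S,4S,6R)-4-(tert-butyldimethylsilyloxy)-1-[(E)-2-iodoethenyl]-2,2,6-trimethyl-7-oxabicyclo[4.1.0]heptane | I/C=C/[C@]12C(C)(C)C[C@H](O[Si](C)(C)C(C)(C)C)C[C@@]1(C)O2
F4 | step 18 | (1R,2R,4S)-4-(tert-butyldimethylsilyloxy)-1-[(E)-2-iodoethenyl]-2,6,6-trimethylcyclohexane-1,2-diol | I/C=C/[C@@]1(O)C(C)(C)C[C@H](O[Si](C)(C)C(C)(C)C)C[C@@]1(C)O
F5 | step 18 | (1R,2R,4S)-4-(tert-butyldimethylsilyloxy)-2,6,6-trimethyl-1-[(1E)-4-(trimethylsilyl)but-1-en-3-yn-1-yl]cyclohexane-1,2-diol | C[Si](C)(C)C#C/C=C/[C@@]1(O)C(C)(C)C[C@H](O[Si](C)(C)C(C)(C)C)C[C@@]1(C)O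
F6 | step 11 | ethyl (2E,4E)-5-[(1S,4S,6R)-4-(tert-butyldimethylsilyloxy)-2,2,6-trimethyl-7-oxabicyclo[4.1.0]heptan-1-yl]-3-methylpenta-2,4-dienoate | CCOC(=O)/C=C(C)/C=C/[C@]12C(C)(C)C[C@H](O[Si](C)(C)C(C)(C)C)C[C@@]1(C)O2
F7 | step 11 | (2E,4E)-5-[(1S,4S,6R)-4-(tert-butyldimethylsilyloxy)-2,2,6-trimethyl-7-oxabicyclo[4.1.0]heptan-1-yl]-3-methylpenta-2,4-dien-1-ol | OC/C=C(C)/C=C/[C@]12C(C)(C)C[C@H](O[Si](C)(C)C(C)(C)C)C[C@@]1(C)O2
F8 | step 11 | (2E)-3-[(2R,6S,7aR)-6-(tert-butyldimethylsilyloxy)-4,4,7a-trimethyl-2,4,5,6,7,7a-hexahydro-1-benzofuran-2-yl]but-2-en-1-ol | OC/C=C(\C)[C@H]1C=C2C(C)(C)C[C@H](O[Si](C)(C)C(C)(C)C)C[C@@]2(C)O1
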